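The data were computed for an exercise, noise included.

Monday's flask, started with 0.250 M of Prd already in it, has added 0.2275 M by 32 min, and Friday's flask, started without any, has made about the same, 0.2254 M. The gap is about the scatter of one reading, so I treat added Prd as a bystander and read a single curve.

| setting | Friday's | Monday's | Wednesday's |
|---|---|---|---|
| Sub | 0.500 M | 0.500 M | 0.250 M |
| Rgt | 1.50 M | 1.50 M | 0.750 M |
| Prd |  | 0.250 M |  |
| time |  |  | 32 min |

- Friday's run (time / min: [Prd] / M): 4.6: 0.0459; 9.1: 0.0819; 14: 0.1203; 18: 0.1450; 23: 0.1821; 27: 0.1994; 32: 0.2254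
- Monday's run (time / min: [Prd] / M): 4.6: 0.2932; 9.1: 0.3302; 14: 0.3711; 18: 0.3957; 23: 0.4287; 27: 0.4512; 32: 0.4775

(scatter of a reading: 0.002 M)

- Prd in the Wednesday's run at 32 min, as a share of the Sub charged

- Overall: Sub + Rgt -> Prd.
- Constant volume, constant temperature.
- What is held in complexes is read along with the free species.
- "The second partner" is Rgt.

Rgt stands at 3.00 times Sub in each flask, so Sub is the limiting reagent and falls in a nearly pseudo-first-order way. That lets me fold the givens into one number. Friday's last reading gives an exposure of 0.599, which is the rate constant times the mean Rgt times the time. It counts the e-fold falls Sub has taken, and the share of Sub left is exp(−exposure).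

With Friday's mean Rgt of 1.39 M, the constant reads 0.0135 L mol⁻¹ min⁻¹. Is one number enough? At 14 min in Friday's flask it predicts 0.119 M against the reading 0.1203 M, a gap of 0.00118 M, less than the scatter of 0.002 M. But that test stays near Friday's Rgt, so first order in Rgt at Wednesday's 0.750 M is my assumption.

Wednesday's charges are half of Friday's. A first pass with Rgt held at its charge turns 0.0692 M, and the mean Rgt that follows gives an exposure of 0.309, so I commit to 26.6% of Sub. The forecast says 28%, somewhat more than my figure, within 25% to 37%, warning that “the Rgt order is only weakly determined”.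

Wednesday's flask gives 28.6%.

    Sub + Rgt → Prd (0.01260 L mol⁻¹ min⁻¹)
    Sub + 2 Rgt → Prd + Rgt (0.2358 L² mol⁻² min⁻¹)
    2 Rgt ⇌ Rgt2, settled at all times (4.730 L mol⁻¹)
    Sub + Rgt ⇌ Sub.Rgt, settled at all times (1.450 L mol⁻¹)

That is an exposure of 0.336, against my 0.309 and Friday's 0.599. Exposure came close to following Rgt in simple proportion because the pairing of Rgt into Rgt2 brings the apparent order in Rgt to 0.94, where the run without that pairing shows 1.5. That run, on Wednesday's charges, gives 76.9%, an exposure of 1.47, which is 4.36 times the real flask's.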